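**Retrosynthetic overview**

- The target is opened at the C6–C7 bond and the lactone C–O bond. The last flask closes the ten-membered carbocycle first (C6–C7, the bond made by the farnesyl C1–C10 cyclisation in germacrane biogenesis) and then the 12,6-γ-lactone (costunolide-type lactonisation).
- The (Z)-γ-hydroxy-enal electrophile is carried as a 2,5-dihydrofuran-2-ol, made by ester-sparing borane reduction of a butenolide whose ring locks the 4Z alkene. The 2-(bromomethyl)enoate nucleophile comes from cross-metathesis of a cis alkene.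
- The butenolide comes from an erythro-selective vinylogous aldol of 4-methylfuran-2(5H)-one with a C2 aldehyde (sets C2 and C3).
- The aldehyde comes from anti-Markovnikov Wacker oxidation of the vinyl group of an angeloylated anti-crotylation adduct of (Z)-hex-3-enal (sets C9 and C10).

Convention and assumption: germacrane numbering is used (C6 = lactone carbinol carbon, C7 = ring-fusion carbon bearing C11, C4=C5 = ring alkene, C9 = angeloyloxy carbon). In this numbering the target is 2S,3R,4Z,6R,7S,9S,10R, the 2,3-diol is erythro, the 9-O/10-Me pair is anti and the lactone is trans-fused. The reagent antipode named is that expected to give the drawn sense; in step 5, the catalyst pseudoenantiomer that furnishes 15 is the one used.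

**Route**

Step 1
Reactants: 1 (Z)-hex-3-en-1-ol
Product: 2 (Z)-hex-3-enal
Conditions: Dess–Martin periodinane, CH2Cl2, 0 °C to rt; crude solution used at once
Reagents that add atoms: none
Why: Dess–Martin oxidation is mild enough to give the β,γ-unsaturated aldehyde without moving the cis alkene into conjugation, and no stereocentre is involved.

Step 2
Reactants: 2 (Z)-hex-3-enal; 3 (E)-but-2-ene
Product: 7 (3R,4S,6Z)-3-methylnona-1,6-dien-4-ol, via (E)-crotylpotassium 4 (not isolated), via (E)-crotyldiisopinocampheylborane 5 (not isolated), via borinate ester 6 (not isolated)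
Conditions: 3, KOt-Bu, n-BuLi, THF, −78 to −45 °C; (+)-Ipc2BOMe, −78 °C; BF3·OEt2; 2, −78 °C; NaOH, H2O2, rt
Reagents that add atoms: (E)-but-2-ene, C/C=C/C
Why: Brown crotylboration proceeds through a closed chair transition state, so the E-crotyl geometry gives the anti O/Me pair, and the isopinocampheyl groups of the (−)-α-pinene series direct addition to the Re face of the aldehyde, setting C9 (S) and C10 (R).

Step 3
Reactants: 7 (3R,4S,6Z)-3-methylnona-1,6-dien-4-ol; 8 angelic acid
Product: 10 (3R,4S,6Z)-3-methylnona-1,6-dien-4-yl (2Z)-2-methylbut-2-enoate, via angelic 2,4,6-trichlorobenzoic anhydride 9 (not isolated)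
Conditions: 8, 2,4,6-trichlorobenzoyl chloride, Et3N, toluene, rt; then 7, toluene, 80 °C (no DMAP)
Reagents that add atoms: angelic acid, C/C=C(/C)C(=O)O
Why: Mixed-anhydride (Yamaguchi-type) esterification without a nucleophilic catalyst acylates the hindered secondary alcohol with retention at C9 and avoids Z-to-E isomerisation of the angeloyl group to tigloyl; placing the ester here means no later hydroxyl has to be differentiated.

Step 4
Reactants: 10 (3R,4S,6Z)-3-methylnona-1,6-dien-4-yl (2Z)-2-methylbut-2-enoate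
Product: 11 (3R,4S,6Z)-3-methyl-1-oxonon-6-en-4-yl (2Z)-2-methylbut-2-enoate
Conditions: PdCl2(PhCN)2 (10 mol %), CuCl2·2H2O (10 mol %), AgNO2 (5 mol %), O2 (1 atm), t-BuOH/MeNO2 15:1, rt
Reagents that add atoms: dioxygen, O=O
Why: The nitrite-modified, aldehyde-selective (anti-Markovnikov) Wacker oxidation attacks only the monosubstituted alkene, helped by the allylic branch and the homoallylic ester, and leaves the internal cis alkene, the angelate and both stereocentres untouched.

Step 5
Reactants: 11 (3R,4S,6Z)-3-methyl-1-oxonon-6-en-4-yl (2Z)-2-methylbut-2-enoate; 12 4-methylfuran-2(5H)-one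
Product: 15 (1S,3R,4S,6Z)-1-hydroxy-3-methyl-1-[(2R)-3-methyl-5-oxo-2,5-dihydrofuran-2-yl]non-6-en-4-yl (2Z)-2-methylbut-2-enoate, via 4-methyl-2-(trimethylsilyloxy)furan 13 (not isolated), via trimethylsilyl ether 14 (not isolated)
Conditions: 12 (1.5 equiv), N,O-bis(trimethylsilyl)acetamide (2 equiv), N-(9-anthracenylmethyl)cinchoninium or N-(9-anthracenylmethyl)cinchonidinium 4-methoxyphenoxide (10 mol %; pseudoenantiomer chosen for the C2 and C3 configurations of 15), THF, −40 °C; then 1 M HCl, THF, 0 °C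
Reagents that add atoms: 4-methylfuran-2(5H)-one, CC1=CC(=O)OC1
Why: This is a vinylogous Mukaiyama aldol reaction with in-situ silylation under chiral ammonium aryloxide ion-pair catalysis: the silyl dienol ether 13 attacks through its 5-position in the open, antiperiplanar transition state of the fluoride/aryloxide manifold (erythro-selective, unlike the threo-selective Lewis-acid manifold) while the chosen cinchona cation shields one aldehyde face, which should set C2 (S) and C3 (R) together and lock the future C4=C5 alkene as Z inside the butenolide ring.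

Step 6
Reactants: 15 (1S,3R,4S,6Z)-1-hydroxy-3-methyl-1-[(2R)-3-methyl-5-oxo-2,5-dihydrofuran-2-yl]non-6-en-4-yl (2Z)-2-methylbut-2-enoate; 16 methyl 2-(bromomethyl)prop-2-enoate
Product: 17 methyl (2Z,5S,6R,8S)-2-(bromomethyl)-8-hydroxy-6-methyl-5-{[(2Z)-2-methylbut-2-enoyl]oxy}-8-[(2R)-3-methyl-5-oxo-2,5-dihydrofuran-2-yl]oct-2-enoate
Conditions: 16 (8 equiv), second-generation Hoveyda–Grubbs catalyst (10 mol %), CH2Cl2, 40 °C
Reagents that add atoms: methyl 2-(bromomethyl)prop-2-enoate, C=C(CBr)C(=O)OC
Why: Olefin cross-metathesis of the cis-disubstituted alkene with the 1,1-disubstituted acrylate (by analogy with methacrylate and itaconate partners) expels but-1-ene and gives the thermodynamically preferred trisubstituted enoate with the chain trans to the ester (Z by CIP), while the butenolide and angelate alkenes are too hindered and electron-poor to react.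

Step 7
Reactants: 17 methyl (2Z,5S,6R,8S)-2-(bromomethyl)-8-hydroxy-6-methyl-5-{[(2Z)-2-methylbut-2-enoyl]oxy}-8-[(2R)-3-methyl-5-oxo-2,5-dihydrofuran-2-yl]oct-2-enoate
Product: 19 methyl (2Z,5S,6R,8S)-2-(bromomethyl)-8-hydroxy-8-[(2R)-5-hydroxy-3-methyl-2,5-dihydrofuran-2-yl]-6-methyl-5-{[(2Z)-2-methylbut-2-enoyl]oxy}oct-2-enoate (anomer mixture), via bis(disiamylborinate) 18 (not isolated)
Conditions: Sia2BH (4 equiv, from BH3·THF and 2-methylbut-2-ene), THF, 0 °C to rt; H2O, pH 7 buffer
Reagents that add atoms: none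
Why: Dialkylborane lactone-to-lactol reduction: disiamylborane reduces lactones to lactols but not carboxylic esters (the basis of its use on O-acylated aldonolactones) and does not hydroborate trisubstituted or electron-poor alkenes, so the angelate, the bromomethyl enoate and all stereocentres should survive; the new hemiacetal carbon is an inconsequential anomer mixture.

Step 8
Reactants: 19 methyl (2Z,5S,6R,8S)-2-(bromomethyl)-8-hydroxy-8-[(2R)-5-hydroxy-3-methyl-2,5-dihydrofuran-2-yl]-6-methyl-5-{[(2Z)-2-methylbut-2-enoyl]oxy}oct-2-enoate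
Product: 22 (2S,3R,4Z,6R,7S,9S,10R)-9-angeloyloxy-2,3-dihydroxygermacra-4,11(13)-dien-12,6-olide (target), via allylindium dibromide 20 (not isolated), via hydroxy ester 21 (not isolated)
Conditions: In powder (6 equiv), THF/sat. aq. NH4Cl 3:1, 19 added by syringe pump (final 1 mM), 30 °C; then PPTS (10 mol %), CH2Cl2, rt
Reagents that add atoms: none
Why: Proposed new method: indium inserts into the allylic C–Br bond to give the 2-(methoxycarbonyl)allylindium 20, the lactol opens reversibly in the aqueous medium to the (Z)-γ-hydroxy-enal, and γ-attack of C7 on the C6 aldehyde through a six-membered Barbier transition state closes the ten-membered ring at the bond made by the farnesyl C1–C10 cyclisation in germacrane biosynthesis, after which the C6 hydroxyl closes the 12,6-lactone (costunolide-type lactonisation) with loss of methanol; C6 (R) should arise because 1,3-allylic strain keeps C3–H and C6–H in the plane of the Z alkene (s-trans enal), which puts the C2–C3 and C6–C7 ring bonds on opposite faces so that C7 adds on the face of the C3 hydroxyl, and C7 (S) because the ten-membered transition state places C5 and C8 antiperiplanar across the forming bond, which can only give the trans-fused lactone; the closest known reactions are indium-mediated allylations of unprotected aldoses (lactols) with 2-(bromomethyl)acrylates in water and CrCl2- or zinc-mediated Barbier macrocyclisations of 2-(bromomethyl)enoate aldehydes to 6,7-trans germacranolides.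

**Compound list**

1 | (Z)-hex-3-en-1-ol | OCC/C=C\CC | starting material
2 | (Z)-hex-3-enal | O=CC/C=C\CC | intermediate
3 | (E)-but-2-ene | C/C=C/C | starting material
4 | (E)-crotylpotassium | C/C=C/[CH2-].[K+] | intermediate
5 | (E)-crotyldiisopinocampheylborane (isopinocampheyl groups of the (−)-α-pinene series) | C/C=C/CB([C@H]1C[C@H]2C[C@@H]([C@@H]1C)C2(C)C)[C@H]1C[C@H]2C[C@@H]([C@@H]1C)C2(C)C | intermediate
6 | diisopinocampheylborinate ester of 7 | C=C[C@@H](C)[C@@H](OB([C@H]1C[C@H]2C[C@@H]([C@@H]1C)C2(C)C)[C@H]1C[C@H]2C[C@@H]([C@@H]1C)C2(C)C)C/C=C\CC | intermediate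
7 | (3R,4S,6Z)-3-methylnona-1,6-dien-4-ol | C=C[C@@H](C)[C@@H](O)C/C=C\CC | intermediate
8 | angelic acid, (2Z)-2-methylbut-2-enoic acid | C/C=C(/C)C(=O)O | starting material
9 | angelic 2,4,6-trichlorobenzoic anhydride | C/C=C(/C)C(=O)OC(=O)c1c(Cl)cc(Cl)cc1Cl | intermediate
10 | (3R,4S,6Z)-3-methylnona-1,6-dien-4-yl (2Z)-2-methylbut-2-enoate | C=C[C@@H](C)[C@@H](OC(=O)/C(C)=C\C)C/C=C\CC | intermediate
11 | (3R,4S,6Z)-3-methyl-1-oxonon-6-en-4-yl (2Z)-2-methylbut-2-enoate | O=CC[C@@H](C)[C@@H](OC(=O)/C(C)=C\C)C/C=C\CC | intermediate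
12 | 4-methylfuran-2(5H)-one | CC1=CC(=O)OC1 | starting material
13 | 4-methyl-2-(trimethylsilyloxy)furan | Cc1coc(O[Si](C)(C)C)c1 | intermediate
14 | trimethylsilyl ether of 15 | CC1=CC(=O)O[C@H]1[C@@H](O[Si](C)(C)C)C[C@@H](C)[C@@H](OC(=O)/C(C)=C\C)C/C=C\CC | intermediate
15 | (1S,3R,4S,6Z)-1-hydroxy-3-methyl-1-[(2R)-3-methyl-5-oxo-2,5-dihydrofuran-2-yl]non-6-en-4-yl (2Z)-2-methylbut-2-enoate (erythro butenolide) | CC1=CC(=O)O[C@H]1[C@@H](O)C[C@@H](C)[C@@H](OC(=O)/C(C)=C\C)C/C=C\CC | intermediate
16 | methyl 2-(bromomethyl)prop-2-enoate | C=C(CBr)C(=O)OC | starting material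
17 | methyl (2Z,5S,6R,8S)-2-(bromomethyl)-8-hydroxy-6-methyl-5-{[(2Z)-2-methylbut-2-enoyl]oxy}-8-[(2R)-3-methyl-5-oxo-2,5-dihydrofuran-2-yl]oct-2-enoate | CC1=CC(=O)O[C@H]1[C@@H](O)C[C@@H](C)[C@@H](OC(=O)/C(C)=C\C)C/C=C(\CBr)C(=O)OC | intermediate
18 | bis(disiamylborinate) of lactol 19 (both hydroxyl oxygens on boron) | CC1=CC(OB(C(C)C(C)C)C(C)C(C)C)O[C@H]1[C@@H](OB(C(C)C(C)C)C(C)C(C)C)C[C@@H](C)[C@@H](OC(=O)/C(C)=C\C)C/C=C(\CBr)C(=O)OC | intermediate
19 | methyl (2Z,5S,6R,8S)-2-(bromomethyl)-8-hydroxy-8-[(2R)-5-hydroxy-3-methyl-2,5-dihydrofuran-2-yl]-6-methyl-5-{[(2Z)-2-methylbut-2-enoyl]oxy}oct-2-enoate (lactol, anomer mixture) | CC1=CC(O)O[C@H]1[C@@H](O)C[C@@H](C)[C@@H](OC(=O)/C(C)=C\C)C/C=C(\CBr)C(=O)OC | intermediate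
20 | allylindium dibromide formed from 19 (drawn as the monoallyl species) | CC1=CC(O)O[C@H]1[C@@H](O)C[C@@H](C)[C@@H](OC(=O)/C(C)=C\C)C/C=C(\C[In](Br)Br)C(=O)OC | intermediate
21 | methyl 2-[(1S,2R,3Z,5R,6S,8R,9S)-2,5,6-trihydroxy-4,8-dimethyl-9-{[(2Z)-2-methylbut-2-enoyl]oxy}cyclodec-3-en-1-yl]prop-2-enoate | O[C@@H]1/C=C(/C)[C@@H](O)[C@@H](O)C[C@@H](C)[C@@H](OC(=O)/C(C)=C\C)C[C@H]1C(=C)C(=O)OC | intermediate
22 | (2S,3R,4Z,6R,7S,9S,10R)-9-angeloyloxy-2,3-dihydroxygermacra-4,11(13)-dien-12,6-olide (CNP0229085.1) | C=C1C(=O)O[C@@H]2/C=C(/C)[C@@H](O)[C@@H](O)C[C@@H](C)[C@@H](OC(=O)/C(C)=C\C)C[C@@H]12 | target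

**Step count and risks**

Total step count: 8. Longest linear sequence: 8 steps (1 to 22); all other inputs are commercial.

The three steps most likely to fail:

Step 8 (macrocyclising Barbier allylation and lactonisation). The risks are protonolysis of the allylindium before ring closure, dehydration of the lactol to a furan, and the wrong C6/C7 diastereomer. The fallback sets out from 19 and comes back at 22. 2-Methoxypropene with PPTS in CH2Cl2 at 0 °C traps the open hydroxy-enal as the acetonide-protected (Z)-enal F1. CrCl2 in degassed DMF/THF at high dilution then closes the same C6–C7 bond under anhydrous Nozaki–Hiyama–Kishi-type conditions on a fully protected, conformationally defined enal and gives the acetonide lactone F2. Aqueous acetic acid at rt removes the acetonide to give 22.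

Step 5 (erythro- and face-selective vinylogous aldol). The risks are a threo-rich mixture or attack through the 3-position of the furan. The fallback sets out from 11 and comes back at 15. The silyl dienol ether 13 is prepared separately (Me3SiCl, Et3N) and added to 11 under Ti(Oi-Pr)4/BINOL catalysis, the threo-selective Lewis-acid manifold, to give the C2-epimeric threo butenolide F3. Mitsunobu inversion with chloroacetic acid, PPh3 and DIAD gives the inverted chloroacetate F4. Thiourea with NaHCO3 in ethanol removes the chloroacetyl group without touching the angelate and gives 15.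

Step 7 (lactone-to-lactol reduction beside two esters and an allylic bromide). The risks are a sluggish or unselective reduction of the conjugated lactone. The fallback sets out from 11 and comes back at 19; it replaces the butenolide by a furan that is oxidised rather than reduced to the enal level.
- 2-Bromo-3-methylfuran is converted (n-BuLi, ZnCl2, Et2Zn) into ethyl(3-methylfuran-2-yl)zinc F5, which adds to 11 in the presence of the amino-alcohol ligand MIB to give the (1S)-furyl carbinol F6.
- Cross-metathesis with 16, as in step 6, gives the bromomethyl enoate F7.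
- Achmatowicz oxidation (NBS, NaHCO3, THF/H2O, 0 °C) gives the pyranone hemiacetal F8.
- Luche reduction (NaBH4, CeCl3·7H2O, MeOH, −78 °C) gives the trans (erythro) dihydropyran-diol F9.
- F9 is the six-membered ring tautomer of 19 and equilibrates with it through the open hydroxy-enal in the aqueous medium of step 8, so the route is rejoined at 19.

**Further compounds**

F1 | step 8 | methyl (2Z,5S,6R)-2-(bromomethyl)-7-{(4S,5R)-2,2-dimethyl-5-[(2Z)-4-oxobut-2-en-2-yl]-1,3-dioxolan-4-yl}-6-methyl-5-{[(2Z)-2-methylbut-2-enoyl]oxy}hept-2-enoate | O=C/C=C(/C)[C@H]1OC(C)(C)O[C@H]1C[C@@H](C)[C@@H](OC(=O)/C(C)=C\C)C/C=C(\CBr)C(=O)OC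
F2 | step 8 | 2,3-O-isopropylidene derivative of 22 | C=C1C(=O)O[C@@H]2/C=C(/C)[C@H]3OC(C)(C)O[C@H]3C[C@@H](C)[C@@H](OC(=O)/C(C)=C\C)C[C@@H]12
F3 | step 5 | (1R,3R,4S,6Z)-1-hydroxy-3-methyl-1-[(2R)-3-methyl-5-oxo-2,5-dihydrofuran-2-yl]non-6-en-4-yl (2Z)-2-methylbut-2-enoate (threo butenolide) | CC1=CC(=O)O[C@H]1[C@H](O)C[C@@H](C)[C@@H](OC(=O)/C(C)=C\C)C/C=C\CC
F4 | step 5 | chloroacetate of 15 | CC1=CC(=O)O[C@H]1[C@@H](OC(=O)CCl)C[C@@H](C)[C@@H](OC(=O)/C(C)=C\C)C/C=C\CC
F5 | step 7 | ethyl(3-methylfuran-2-yl)zinc | CC[Zn]c1occc1C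
F6 | step 7 | (1S,3R,4S,6Z)-1-hydroxy-3-methyl-1-(3-methylfuran-2-yl)non-6-en-4-yl (2Z)-2-methylbut-2-enoate | Cc1ccoc1[C@@H](O)C[C@@H](C)[C@@H](OC(=O)/C(C)=C\C)C/C=C\CC
F7 | step 7 | methyl (2Z,5S,6R,8S)-2-(bromomethyl)-8-hydroxy-6-methyl-8-(3-methylfuran-2-yl)-5-{[(2Z)-2-methylbut-2-enoyl]oxy}oct-2-enoate | Cc1ccoc1[C@@H](O)C[C@@H](C)[C@@H](OC(=O)/C(C)=C\C)C/C=C(\CBr)C(=O)OC
F8 | step 7 | methyl (2Z,5S,6R)-2-(bromomethyl)-7-[(2S)-6-hydroxy-4-methyl-3-oxo-3,6-dihydro-2H-pyran-2-yl]-6-methyl-5-{[(2Z)-2-methylbut-2-enoyl]oxy}hept-2-enoate | O=C1C(C)=CC(O)O[C@H]1C[C@@H](C)[C@@H](OC(=O)/C(C)=C\C)C/C=C(\CBr)C(=O)OC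
F9 | step 7 | methyl (2Z,5S,6R)-2-(bromomethyl)-7-[(2S,3R)-3,6-dihydroxy-4-methyl-3,6-dihydro-2H-pyran-2-yl]-6-methyl-5-{[(2Z)-2-methylbut-2-enoyl]oxy}hept-2-enoate | O[C@@H]1C(C)=CC(O)O[C@H]1C[C@@H](C)[C@@H](OC(=O)/C(C)=C\C)C/C=C(\CBr)C(=O)OC
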